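## Plan

- The 5-OH is traced back to a 5-OMe group (peri to the C4 carbonyl) and C3–H to C3–Cl. The pyranone is then cut at C2–C3 and C3–C4, which takes out C3 as a one-carbon unit (chloroform) and leaves a 2-aryl-3-silyloxybenzofuran.
- This cut is possible because C3 is the only pyranone carbon that carries nothing but hydrogen, and it lies between C2 (aryl, O1) and the C4 carbonyl. Without it the hetero ring is a furan whose C2=C3 bond is a doubly oxygenated enol ether that can take up a carbene.
- The benzofuranone behind the furan is cut at C3–C3a (Friedel–Crafts acylation) and O1–C2 (phenoxide SN2), giving 2,3,5-trimethoxyphenol and an α-bromo-(2,3-dimethoxyphenyl)acetate.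
- Forward: the A-ring phenol is made from 2-hydroxy-4,6-dimethoxybenzaldehyde; ether formation and acylation close the furanone ring first; silylation aromatises it; one-carbon insertion expands the furan to the pyranone; dechlorination and 5-O-demethylation finish.
- Stereochemistry: the target has no stereocentre; stereocentres in intermediates are racemic and are erased on the way.

Key step: step 11

Remark: since the target contains no stereogenic element, "single enantiomer" is taken to mean the one achiral compound, and no enantiocontrol is planned.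

## Route

Step 1
Reactants: 1 2-hydroxy-4,6-dimethoxybenzaldehyde
Product: 2 2-(benzyloxy)-4,6-dimethoxybenzaldehyde
Conditions: BnBr, K2CO3, DMF, 60 °C
Reagents that add atoms: benzyl bromide, BrCc1ccccc1
Why: Williamson ether synthesis on the only acidic hydroxyl; the benzyl group masks the oxygen that later becomes O1, so that the oxygen introduced in step 2 can be methylated on its own.

Step 2
Reactants: 2 2-(benzyloxy)-4,6-dimethoxybenzaldehyde
Product: 4 2-(benzyloxy)-4,6-dimethoxyphenol, via aryl formate 3 (not isolated)
Conditions: mCPBA, CH2Cl2, 0 °C → rt; aq. NaHCO3 wash; then K2CO3 (cat.), MeOH, rt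
Reagents that add atoms: 3-chloroperoxybenzoic acid, OOC(=O)c1cccc(Cl)c1
Why: Baeyer–Villiger (Dakin-type) oxidation, in which the electron-rich trialkoxyaryl group should migrate in preference to hydrogen to give the formate, which mild methanolysis cleaves.

Step 3
Reactants: 4 2-(benzyloxy)-4,6-dimethoxyphenol
Product: 5 1-(benzyloxy)-2,3,5-trimethoxybenzene
Conditions: MeI, K2CO3, DMF, rt
Reagents that add atoms: iodomethane, CI
Why: Williamson O-methylation of the only free hydroxyl, which fixes the oxygen that becomes the 8-methoxy group of the flavone.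

Step 4
Reactants: 5 1-(benzyloxy)-2,3,5-trimethoxybenzene
Product: 6 2,3,5-trimethoxyphenol
Conditions: H2 (1 atm), 10% Pd/C, EtOAc/MeOH, rt
Reagents that add atoms: none
Why: Catalytic hydrogenolysis of the benzyl ether; the aryl methyl ethers are inert, so the hydroxyl set free is the one that becomes O1.

Step 5
Reactants: 7 (2,3-dimethoxyphenyl)acetic acid
Product: 8 methyl (2,3-dimethoxyphenyl)acetate
Conditions: MeOH, H2SO4 (cat.), reflux
Reagents that add atoms: methanol, CO
Why: Fischer esterification, which blocks the acid for the radical bromination and the phenoxide alkylation that follow.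

Step 6
Reactants: 8 methyl (2,3-dimethoxyphenyl)acetate
Product: 9 methyl bromo(2,3-dimethoxyphenyl)acetate (racemic)
Conditions: NBS, AIBN (cat.), PhCF3, 80 °C
Reagents that add atoms: N-bromosuccinimide, O=C1CCC(=O)N1Br
Why: Wohl–Ziegler radical bromination at the C–H that is both benzylic and α to the ester, with the nonpolar medium and low bromine concentration disfavouring ionic bromination of the dimethoxyarene; the new stereocentre is racemic and needs no control.

Step 7
Reactants: 6 2,3,5-trimethoxyphenol; 9 methyl bromo(2,3-dimethoxyphenyl)acetate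
Product: 10 methyl (2,3-dimethoxyphenyl)(2,3,5-trimethoxyphenoxy)acetate (racemic)
Conditions: K2CO3, acetone, 55 °C
Reagents that add atoms: none
Why: Williamson ether synthesis (SN2) of the phenoxide on a secondary bromide activated by both the ester and the aryl group, forming the future O1–C2 bond; the stereocentre stays racemic and is removed in step 10.

Step 8
Reactants: 10 methyl (2,3-dimethoxyphenyl)(2,3,5-trimethoxyphenoxy)acetate
Product: 11 (2,3-dimethoxyphenyl)(2,3,5-trimethoxyphenoxy)acetic acid (racemic)
Conditions: LiOH·H2O, THF/MeOH/H2O, rt; then 1 M HCl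
Reagents that add atoms: lithium hydroxide, [Li+].[OH-]
Why: Ester saponification; the benzylic aryl ether and the methyl ethers are stable to hydroxide at room temperature.

Step 9
Reactants: 11 (2,3-dimethoxyphenyl)(2,3,5-trimethoxyphenoxy)acetic acid
Product: 13 2-(2,3-dimethoxyphenyl)-4,6,7-trimethoxy-1-benzofuran-3(2H)-one (racemic), via mixed trifluoroacetic anhydride 12 (not isolated)
Conditions: TFAA, CH2Cl2, 0 °C → rt (argon); then aq. NaHCO3
Reagents that add atoms: none
Why: Intramolecular Friedel–Crafts acylation through the mixed anhydride onto the only free carbon ortho to the ether oxygen, which is para to one methoxy group and ortho to another, so the five-membered ketone ring should close with an unambiguous A-ring pattern and no new stereocentre.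

Step 10
Reactants: 13 2-(2,3-dimethoxyphenyl)-4,6,7-trimethoxy-1-benzofuran-3(2H)-one
Product: 14 tert-butyl{[2-(2,3-dimethoxyphenyl)-4,6,7-trimethoxy-1-benzofuran-3-yl]oxy}dimethylsilane
Conditions: TBSOTf, Et3N, CH2Cl2, 0 °C → rt (argon)
Reagents that add atoms: tert-butyldimethylsilyl trifluoromethanesulfonate, CC(C)(C)[Si](C)(C)OS(=O)(=O)C(F)(F)F
Why: Soft enolisation and O-silylation (silyl enol ether formation) of a ketone whose C2–H is benzylic, α-oxygenated and α to the carbonyl; the gain of benzofuran aromaticity should favour O- over C-silylation, and the C2 stereocentre disappears.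

Step 11
Reactants: 14 tert-butyl{[2-(2,3-dimethoxyphenyl)-4,6,7-trimethoxy-1-benzofuran-3-yl]oxy}dimethylsilane; 15 chloroform
Product: 18 3-chloro-2-(2,3-dimethoxyphenyl)-5,7,8-trimethoxy-4H-chromen-4-one, via dichlorocyclopropane adduct 16 (not isolated), via silyloxyflavylium chloride 17 (not isolated)
Conditions: CHCl3 (5 equiv), KOtBu (4 equiv, added in portions), hexane/toluene, −20 °C → rt
Reagents that add atoms: chloroform, ClC(Cl)Cl
Why: Proposed new method: dichlorocarbene, released by α-elimination from chloroform 15 and KOtBu, should attack as an electrophile the furan C2=C3 bond of 14, the most electron-rich π bond in the molecule because it is an aryl enol ether and a silyl enol ether at once, and give the gem-dichlorocyclopropane 16. Loss of the endo chloride with disrotatory cyclopropyl-to-allyl opening then necessarily breaks the bond opposite the CCl2 carbon, the old C2–C3 ring fusion, with the charge taken up by O1 and the silyloxy oxygen (flavylium chloride 17); chloride then strips the silyl group and leaves the 4-pyranone 18, whose C3 is the former carbene carbon. The closest known reactions are the dihalocarbene ring expansion of ketone silyl enol ethers to α-chloroenones and the Ciamician–Dennstedt-type enlargement of benzofurans, indoles and indenes; their combination on a 2-aryl-3-silyloxybenzofuran to give a flavone is the new element. The pyranone ring arises not by cyclisation but by one-atom ring expansion of the furan, a [2+1] cycloaddition followed by electrocyclic opening, which forms the C2–C3 and C3–C4 bonds of the flavone. No stereocentre survives, since 16 is only a transient cis-fused racemate. The step needs carbene addition at the furan bond and not at the methoxyarenes, which the two oxygen donors on that alkene should secure, and it needs the absence of free enolate (which would be dichloromethylated at C2), which the hindered TBS ether and portionwise base in a cold nonpolar medium with excess chloroform should secure.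

Step 12
Reactants: 18 3-chloro-2-(2,3-dimethoxyphenyl)-5,7,8-trimethoxy-4H-chromen-4-one
Product: 19 2-(2,3-dimethoxyphenyl)-5,7,8-trimethoxy-4H-chromen-4-one
Conditions: 10% Pd/C (cat.), HCO2NH4, MeOH, 60 °C
Reagents that add atoms: none
Why: Palladium-catalysed transfer hydrogenolysis (hydrodehalogenation) of the C3–Cl bond; the cross-conjugated C2=C3 bond of a flavone is reduced only slowly under these conditions and the aryl ethers are inert.

Step 13
Reactants: 19 2-(2,3-dimethoxyphenyl)-5,7,8-trimethoxy-4H-chromen-4-one
Product: 21 2-(2,3-dimethoxyphenyl)-5-hydroxy-7,8-dimethoxy-4H-chromen-4-one (5-hydroxy-2',3',7,8-tetramethoxyflavone), via aryloxydichloroborane 20 (not isolated)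
Conditions: BCl3 (1 M in CH2Cl2, 1.5 equiv), CH2Cl2, −78 → 0 °C; then H2O
Reagents that add atoms: none
Why: Chelation-directed Lewis-acid ether cleavage, in which boron binds the C4 carbonyl and the peri 5-oxygen in a six-membered chelate so that chloride should remove only that methyl group, the other four methoxy groups staying intact, and water releases the phenol from borane 20.

## Compound list

1 | 2-hydroxy-4,6-dimethoxybenzaldehyde | COc1cc(O)c(C=O)c(OC)c1 | starting material
2 | 2-(benzyloxy)-4,6-dimethoxybenzaldehyde | COc1cc(OCc2ccccc2)c(C=O)c(OC)c1 | intermediate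
3 | 2-(benzyloxy)-4,6-dimethoxyphenyl formate | COc1cc(OCc2ccccc2)c(OC=O)c(OC)c1 | intermediate (not isolated)
4 | 2-(benzyloxy)-4,6-dimethoxyphenol | COc1cc(OCc2ccccc2)c(O)c(OC)c1 | intermediate
5 | 1-(benzyloxy)-2,3,5-trimethoxybenzene | COc1cc(OCc2ccccc2)c(OC)c(OC)c1 | intermediate
6 | 2,3,5-trimethoxyphenol | COc1cc(O)c(OC)c(OC)c1 | intermediate
7 | (2,3-dimethoxyphenyl)acetic acid | COc1cccc(CC(=O)O)c1OC | starting material
8 | methyl (2,3-dimethoxyphenyl)acetate | COC(=O)Cc1cccc(OC)c1OC | intermediate
9 | methyl bromo(2,3-dimethoxyphenyl)acetate (racemic) | COC(=O)C(Br)c1cccc(OC)c1OC | intermediate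
10 | methyl (2,3-dimethoxyphenyl)(2,3,5-trimethoxyphenoxy)acetate (racemic) | COC(=O)C(Oc1cc(OC)cc(OC)c1OC)c1cccc(OC)c1OC | intermediate
11 | (2,3-dimethoxyphenyl)(2,3,5-trimethoxyphenoxy)acetic acid (racemic) | OC(=O)C(Oc1cc(OC)cc(OC)c1OC)c1cccc(OC)c1OC | intermediate
12 | (2,3-dimethoxyphenyl)(2,3,5-trimethoxyphenoxy)acetic trifluoroacetic anhydride (racemic) | O=C(OC(=O)C(F)(F)F)C(Oc1cc(OC)cc(OC)c1OC)c1cccc(OC)c1OC | intermediate (not isolated)
13 | 2-(2,3-dimethoxyphenyl)-4,6,7-trimethoxy-1-benzofuran-3(2H)-one (racemic) | COc1cccc(C2Oc3c(OC)c(OC)cc(OC)c3C2=O)c1OC | intermediate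
14 | tert-butyl{[2-(2,3-dimethoxyphenyl)-4,6,7-trimethoxy-1-benzofuran-3-yl]oxy}dimethylsilane | COc1cccc(-c2oc3c(OC)c(OC)cc(OC)c3c2O[Si](C)(C)C(C)(C)C)c1OC | intermediate
15 | chloroform | ClC(Cl)Cl | starting material
16 | tert-butyl{[1,1-dichloro-1a-(2,3-dimethoxyphenyl)-3,4,6-trimethoxy-1,1a-dihydro-6bH-cyclopropa[b][1]benzofuran-6b-yl]oxy}dimethylsilane (racemic, cis-fused; one enantiomer drawn) | COc1cccc([C@@]23Oc4c(OC)c(OC)cc(OC)c4[C@]2(O[Si](C)(C)C(C)(C)C)C3(Cl)Cl)c1OC | intermediate (not isolated)
17 | 4-[(tert-butyldimethylsilyl)oxy]-3-chloro-2-(2,3-dimethoxyphenyl)-5,7,8-trimethoxychromenylium chloride | COc1cccc(-c2[o+]c3c(OC)c(OC)cc(OC)c3c(O[Si](C)(C)C(C)(C)C)c2Cl)c1OC.[Cl-] | intermediate (not isolated)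
18 | 3-chloro-2-(2,3-dimethoxyphenyl)-5,7,8-trimethoxy-4H-chromen-4-one | COc1cccc(-c2oc3c(OC)c(OC)cc(OC)c3c(=O)c2Cl)c1OC | intermediate
19 | 2-(2,3-dimethoxyphenyl)-5,7,8-trimethoxy-4H-chromen-4-one | COc1cccc(-c2cc(=O)c3c(OC)cc(OC)c(OC)c3o2)c1OC | intermediate
20 | dichloro{[2-(2,3-dimethoxyphenyl)-7,8-dimethoxy-4-oxo-4H-chromen-5-yl]oxy}borane | COc1cccc(-c2cc(=O)c3c(OB(Cl)Cl)cc(OC)c(OC)c3o2)c1OC | intermediate (not isolated)
21 | 2-(2,3-dimethoxyphenyl)-5-hydroxy-7,8-dimethoxy-4H-chromen-4-one (5-hydroxy-2',3',7,8-tetramethoxyflavone) | COc1cccc(-c2cc(=O)c3c(O)cc(OC)c(OC)c3o2)c1OC | target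

## Step count and risks

Total step count: 13 steps.
Longest linear sequence: 11 steps (steps 1–4, then 7–13); the arylacetate branch (steps 5–6) joins at step 7.

**Steps most likely to fail**

1. Step 11 (ring expansion). tert-Butoxide may attack silicon before carbene transfer; the enolate set free would then be dichloromethylated at C2. Carbene addition to the crowded tetrasubstituted alkene may also be too slow to compete with carbene decay, or residual base may open the pyranone once it has formed. The fallback builds the pyranone by the classical chalcone route and needs no carbene. It sets out from phenol 6. Acetylation ortho to the hydroxyl (BF3·OEt2, AcOH, 90 °C; the only ortho position free) should give 1-(2-hydroxy-3,4,6-trimethoxyphenyl)ethanone F1. Claisen–Schmidt condensation with commercial 2,3-dimethoxybenzaldehyde (KOH, EtOH, rt) should give (E)-3-(2,3-dimethoxyphenyl)-1-(2-hydroxy-3,4,6-trimethoxyphenyl)prop-2-en-1-one F2. Oxidative cyclisation with catalytic iodine in DMSO at 130 °C should then give flavone 19, where the route is rejoined before step 13.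

2. Step 9 (Friedel–Crafts closure). The activated acyl species may lose carbon monoxide, because the resulting cation is stabilised by the aryloxy oxygen and the o-methoxyphenyl ring; this would compete with closure to the strained five-membered ketone. The enolisable C2–H of the product may also be oxidised by air during isolation. The fallback closes the ring by O-alkylation instead of C-acylation. It sets out from phenol 6 and acid 7. Direct ortho-acylation (BF3·OEt2, 85 °C) should give 2-(2,3-dimethoxyphenyl)-1-(2-hydroxy-3,4,6-trimethoxyphenyl)ethanone F3. α-Bromination of the ketone (CuBr2, EtOAc/CHCl3, reflux) should give 2-bromo-2-(2,3-dimethoxyphenyl)-1-(2-hydroxy-3,4,6-trimethoxyphenyl)ethanone F4. Intramolecular displacement of bromide by the phenol (NaOAc, EtOH, reflux) should form the O1–C2 bond and give benzofuranone 13, where the route is rejoined before step 10.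

3. Step 12 (hydrodechlorination). Insertion of palladium into the C3–Cl bond, which sits on the β-carbon of an enol ether, may be slow, and forcing conditions may begin to saturate the C2=C3 bond. The fallback exchanges the halogen that has to be removed. It sets out from silyl enol ether 14, which is treated with bromoform and KOtBu (hexane/toluene, −20 °C → rt). The reaction should pass through tert-butyl{[1,1-dibromo-1a-(2,3-dimethoxyphenyl)-3,4,6-trimethoxy-1,1a-dihydro-6bH-cyclopropa[b][1]benzofuran-6b-yl]oxy}dimethylsilane F5 and 3-bromo-4-[(tert-butyldimethylsilyl)oxy]-2-(2,3-dimethoxyphenyl)-5,7,8-trimethoxychromenylium bromide F6, neither isolated. It should give 3-bromo-2-(2,3-dimethoxyphenyl)-5,7,8-trimethoxy-4H-chromen-4-one F7. The C–Br bond of F7 is cleaved far more readily (H2 1 atm, Pd/C, Et3N, EtOAc, rt) and should give flavone 19, where the route is rejoined before step 13.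

## Further compounds

F1 | step 11 | 1-(2-hydroxy-3,4,6-trimethoxyphenyl)ethanone | CC(=O)c1c(O)c(OC)c(OC)cc1OC
F2 | step 11 | (E)-3-(2,3-dimethoxyphenyl)-1-(2-hydroxy-3,4,6-trimethoxyphenyl)prop-2-en-1-one | COc1cccc(/C=C/C(=O)c2c(O)c(OC)c(OC)cc2OC)c1OC
F3 | step 9 | 2-(2,3-dimethoxyphenyl)-1-(2-hydroxy-3,4,6-trimethoxyphenyl)ethanone | COc1cccc(CC(=O)c2c(O)c(OC)c(OC)cc2OC)c1OC
F4 | step 9 | 2-bromo-2-(2,3-dimethoxyphenyl)-1-(2-hydroxy-3,4,6-trimethoxyphenyl)ethanone (racemic) | COc1cccc(C(Br)C(=O)c2c(O)c(OC)c(OC)cc2OC)c1OC
F5 | step 12 | tert-butyl{[1,1-dibromo-1a-(2,3-dimethoxyphenyl)-3,4,6-trimethoxy-1,1a-dihydro-6bH-cyclopropa[b][1]benzofuran-6b-yl]oxy}dimethylsilane (racemic, cis-fused; one enantiomer drawn) | COc1cccc([C@@]23Oc4c(OC)c(OC)cc(OC)c4[C@]2(O[Si](C)(C)C(C)(C)C)C3(Br)Br)c1OC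
F6 | step 12 | 3-bromo-4-[(tert-butyldimethylsilyl)oxy]-2-(2,3-dimethoxyphenyl)-5,7,8-trimethoxychromenylium bromide | COc1cccc(-c2[o+]c3c(OC)c(OC)cc(OC)c3c(O[Si](C)(C)C(C)(C)C)c2Br)c1OC.[Br-]
F7 | step 12 | 3-bromo-2-(2,3-dimethoxyphenyl)-5,7,8-trimethoxy-4H-chromen-4-one | COc1cccc(-c2oc3c(OC)c(OC)cc(OC)c3c(=O)c2Br)c1OC
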